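**Assumption:** the target is taken exactly as drawn, i.e. (4R,5S,6R,7R,8S,9S) in germacrane labels (ring C1–C10; C11–C13 = methylene-lactone carbons; C14 = ester carbon on C10; C15 = methyl on C4), with cis-4,5-epoxide, cis-fused 6,12-lactone and ring-cis 1(10)-olefin; in step 11 the ligand antipode that gives Si-face addition is used.

## Retrosynthetic overview

1. Target ⇒ open-chain C15 epoxy aldehyde carrying a 2-(bromomethyl)enoate; one indium Barbier closure makes C6–C7 (the bond a germacrene synthase makes), and the C6 alkoxide then closes the 6,12-lactone.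
2. Open chain ⇒ C9–C10 union (Ni/Cr alkenyl–aldehyde coupling) of fragment A, a (Z)-α-iodoenoate (C1–C6, C10, C14, C15), with fragment B, an α-methacryloyloxy aldehyde (C7–C9, C11–C13).
3. Fragment A ⇒ nerol: Sharpless epoxidation (C4, C5), ozonolysis, iodo-Wittig.
4. Fragment B ⇒ (R)-glyceraldehyde acetonide (C8 from the pool) + methyl acrylate (Baylis–Hillman).
5. Ring order: oxirane (step 1), then the ten-membered carbocycle, then the γ-lactone (both in step 16).

## Route

**Step 1**
Reactants: 1 nerol, (2Z)-3,7-dimethylocta-2,6-dien-1-ol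
Product: 2 (2S,3R)-2,3-epoxynerol, [(2S,3R)-3-methyl-3-(4-methylpent-3-en-1-yl)oxiran-2-yl]methanol
Conditions: Ti(OiPr)4 (5 mol%), L-(+)-diethyl tartrate (7 mol%), t-BuOOH, 4 Å MS, CH2Cl2, −20 °C
Reagents that add atoms: tert-butyl hydroperoxide, CC(C)(C)OO
Why: Sharpless asymmetric epoxidation acts only on the allylic (Z)-2,3-olefin, and with L-(+)-tartrate the oxygen is delivered to the face that gives the (2S,3R) cis-epoxide, which sets C4 (R) and C5 (S) of the target.

**Step 2**
Reactants: 2 (2S,3R)-2,3-epoxynerol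
Product: 3 triethyl{[(2S,3R)-3-methyl-3-(4-methylpent-3-en-1-yl)oxiran-2-yl]methoxy}silane
Conditions: Et3SiCl, imidazole, CH2Cl2, 0 °C
Reagents that add atoms: chlorotriethylsilane, CC[Si](Cl)(CC)CC
Why: Routine silylation of the primary alcohol masks the future C6 aldehyde as an ether that fluoride removes later without touching the epoxide.

**Step 3**
Reactants: 3 epoxynerol triethylsilyl ether
Product: 4 3-[(2R,3S)-2-methyl-3-{[(triethylsilyl)oxy]methyl}oxiran-2-yl]propanal
Conditions: O3, CH2Cl2, −78 °C; then PPh3, −78 °C → rt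
Reagents that add atoms: ozone, [O-][O+]=O
Why: Ozonolysis with reductive work-up cleaves the only remaining, electron-rich trisubstituted olefin to the C1 aldehyde while epoxide and silyl ether are inert.

**Step 4**
Reactants: 4 epoxy aldehyde; 5 methyl (triphenyl-λ5-phosphanylidene)acetate
Product: 6 methyl (2Z)-2-iodo-5-[(2R,3S)-2-methyl-3-{[(triethylsilyl)oxy]methyl}oxiran-2-yl]pent-2-enoate (fragment A)
Conditions: 5, NIS, CH2Cl2, −20 °C; then 4, 0 °C → rt
Reagents that add atoms: N-iodosuccinimide, O=C1CCC(=O)N1I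
Why: Iodination of the stabilised ylide gives the α-iodo ylide, whose Wittig reaction with an aliphatic aldehyde gives mainly the (Z)-α-iodoenoate (about 9:1, separable), placing iodine cis to C2 so that C9 will later sit cis to C2 as the ring-cis 1(10)-olefin demands.

**Step 5**
Reactants: 7 (R)-2,2-dimethyl-1,3-dioxolane-4-carbaldehyde; 8 methyl acrylate
Product: 9 methyl (3S)-3-[(4R)-2,2-dimethyl-1,3-dioxolan-4-yl]-3-hydroxy-2-methylidenepropanoate
Conditions: DABCO, 1,4-dioxane/H2O (1:1), rt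
Reagents that add atoms: none
Why: Morita–Baylis–Hillman reaction of the activated α-alkoxy aldehyde attaches C11–C13 to C7; C8 comes unchanged from the chiral pool, and the new C7 carbinol (anti epimer major, about 3:1, separable) is only a temporary centre that becomes sp2 in step 15.

**Step 6**
Reactants: 9 Baylis–Hillman adduct
Product: 10 methyl (3S)-3-[(tert-butyldimethylsilyl)oxy]-3-[(4R)-2,2-dimethyl-1,3-dioxolan-4-yl]-2-methylidenepropanoate
Conditions: TBSOTf, 2,6-lutidine, CH2Cl2, −78 → 0 °C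
Reagents that add atoms: tert-butyldimethylsilyl triflate, CC(C)(C)[Si](C)(C)OS(=O)(=O)C(F)(F)F
Why: Silyl triflate silylation of the hindered secondary allylic alcohol gives a β-silyloxy group that cannot be eliminated when C9 later becomes an aldehyde.

**Step 7**
Reactants: 10 silyl ether acetonide
Product: 11 methyl (3S,4R)-3-[(tert-butyldimethylsilyl)oxy]-4,5-dihydroxy-2-methylidenepentanoate
Conditions: AcOH/H2O/THF (4:1:1), 35 °C
Reagents that add atoms: none
Why: Mild aqueous acetic acid hydrolyses the terminal acetonide while the secondary TBS ether survives and the medium is too weakly acidic to lactonise the γ-hydroxy ester.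

**Step 8**
Reactants: 11 diol
Product: 12 methyl (3S,4R)-3-[(tert-butyldimethylsilyl)oxy]-4-hydroxy-2-methylidene-5-[(triethylsilyl)oxy]pentanoate
Conditions: Et3SiCl, imidazole, CH2Cl2, −40 °C
Reagents that add atoms: chlorotriethylsilane, CC[Si](Cl)(CC)CC
Why: At low temperature the primary hydroxyl is silylated selectively over the hindered secondary one.

**Step 9**
Reactants: 12 secondary alcohol
Product: 13 methyl (3S,4R)-3-[(tert-butyldimethylsilyl)oxy]-2-methylidene-4-[(2-methylprop-2-enoyl)oxy]-5-[(triethylsilyl)oxy]pentanoate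
Conditions: methacryloyl chloride, Et3N, DMAP (cat.), CH2Cl2, 0 °C
Reagents that add atoms: methacryloyl chloride, C=C(C)C(=O)Cl
Why: DMAP-catalysed acylation installs the C8 methacrylate at this early point so that the C8 oxygen is never free next to the C12 or C14 ester later (no translactonisation, no diol differentiation problem).

**Step 10**
Reactants: 13 methacrylate
Product: 14 methyl (3S,4S)-3-[(tert-butyldimethylsilyl)oxy]-2-methylidene-4-[(2-methylprop-2-enoyl)oxy]-5-oxopentanoate (fragment B)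
Conditions: (COCl)2, DMSO, CH2Cl2, −78 → −40 °C; then Et3N, −78 °C
Reagents that add atoms: none
Why: Under Swern conditions a primary triethylsilyl ether is cleaved and oxidised directly to the aldehyde while the secondary TBS ether stays, and the cold, brief base treatment preserves the α-acyloxy stereocentre C8.

**Step 11**
Reactants: 6 fragment A; 14 fragment B
Product: 15 dimethyl (3S,4R,5S,6E)-3-[(tert-butyldimethylsilyl)oxy]-5-hydroxy-2-methylidene-4-[(2-methylprop-2-enoyl)oxy]-6-{3-[(2R,3S)-2-methyl-3-{[(triethylsilyl)oxy]methyl}oxiran-2-yl]propylidene}heptanedioate (C9 alcohol, 9S)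
Conditions: CrCl2, NiCl2 (2 mol%), N-[2-(4-isopropyl-4,5-dihydrooxazol-2-yl)-6-methylphenyl]methanesulfonamide (single antipode), Et3N, THF, rt
Reagents that add atoms: none
Why: Nozaki–Hiyama–Kishi coupling: oxidative addition of nickel to the alkenyl iodide and transmetalation give an alkenylchromium that adds only to the aldehyde with retention of olefin geometry, and the chiral sulfonamide ligand on chromium directs addition to the Si face (against the weak Felkin preference of the α-acyloxy aldehyde) to give the 9S carbinol, i.e. the 8,9-syn diol diester pattern.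

**Step 12**
Reactants: 15 C9 alcohol
Product: 16 dimethyl (3S,4R,5S,6E)-5-(acetyloxy)-3-[(tert-butyldimethylsilyl)oxy]-2-methylidene-4-[(2-methylprop-2-enoyl)oxy]-6-{3-[(2R,3S)-2-methyl-3-{[(triethylsilyl)oxy]methyl}oxiran-2-yl]propylidene}heptanedioate
Conditions: Ac2O, pyridine, DMAP (cat.), CH2Cl2, 0 °C
Reagents that add atoms: acetic anhydride, CC(=O)OC(C)=O
Why: Standard DMAP-catalysed acetylation of the secondary allylic alcohol, run cold and fast so that the neighbouring methacrylate does not migrate.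

**Step 13**
Reactants: 16 bis-silyl ether
Product: 17 dimethyl (3S,4S,5S,6E)-5-(acetyloxy)-3-hydroxy-6-{3-[(2R,3S)-3-(hydroxymethyl)-2-methyloxiran-2-yl]propylidene}-2-methylidene-4-[(2-methylprop-2-enoyl)oxy]heptanedioate
Conditions: Et3N·3HF, MeCN, 25–40 °C
Reagents that add atoms: none
Why: Near-neutral amine hydrofluoride cleaves both silyl ethers without opening the epoxide and without the alkoxide formation that would trigger acyl migration.

**Step 14**
Reactants: 17 diol
Product: 18 dimethyl (3S,4S,5S,6E)-5-(acetyloxy)-6-{3-[(2R,3R)-3-formyl-2-methyloxiran-2-yl]propylidene}-3-hydroxy-2-methylidene-4-[(2-methylprop-2-enoyl)oxy]heptanedioate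
Conditions: TEMPO (10 mol%), PhI(OAc)2, CH2Cl2, rt
Reagents that add atoms: none
Why: The oxoammonium oxidation (TEMPO/PhI(OAc)2) takes the unhindered primary epoxy alcohol to the aldehyde much faster than it touches the hindered, electron-poor secondary allylic alcohol.

**Step 15**
Reactants: 18 epoxy aldehyde with free Baylis–Hillman alcohol
Product: 19 dimethyl (2Z,4S,5S,6E)-5-(acetyloxy)-2-(bromomethyl)-6-{3-[(2R,3R)-3-formyl-2-methyloxiran-2-yl]propylidene}-4-[(2-methylprop-2-enoyl)oxy]hept-2-enedioate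
Conditions: NBS, Me2S, CH2Cl2, −20 → 0 °C
Reagents that add atoms: N-bromosuccinimide, O=C1CCC(=O)N1Br
Why: The Corey–Kim-type sulfonium reagent converts the Baylis–Hillman alcohol by SN2′ attack of bromide into the thermodynamically preferred (Z)-2-(bromomethyl)enoate under neutral conditions that spare epoxy aldehyde and esters, erasing the temporary C7 centre.

**Step 16**
Reactants: 19 open-chain bromo aldehyde
Product: 21 methyl (1R,2S,4R,7E,9S,10S,11R)-9-(acetyloxy)-4-methyl-12-methylidene-10-[(2-methylprop-2-enoyl)oxy]-13-oxo-3,14-dioxatricyclo[9.3.0.0(2,4)]tetradec-7-ene-8-carboxylate (target; germacrane labels 4R,5S,6R,7R,8S,9S), via hydroxy diester 20 (not isolated)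
Conditions: In powder, THF/H2O (3:1), 0.002 M, rt; then PPTS (cat.), CH2Cl2, rt
Reagents that add atoms: none
Why: Intramolecular indium Barbier allylation followed by lactonisation: at high dilution the (Z)-2-(methoxycarbonyl)allylindium adds to the C6 aldehyde through a chair transition state (C6–C7 syn, hence the cis-fused lactone), on the alkene face set by the C8 stereocentre (allylic-strain conformer, attack anti to C9, giving 7R) and with indium bridging aldehyde and epoxide oxygens (chelation, giving 6R, 5,6-threo), after which the C6 hydroxyl closes onto the C12 ester.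

## Compound list

1 | nerol, (2Z)-3,7-dimethylocta-2,6-dien-1-ol | CC(C)=CCC/C(C)=C\CO | starting material
2 | (2S,3R)-2,3-epoxynerol | OC[C@@H]1O[C@]1(C)CCC=C(C)C | intermediate
3 | triethyl{[(2S,3R)-3-methyl-3-(4-methylpent-3-en-1-yl)oxiran-2-yl]methoxy}silane | CC[Si](CC)(CC)OC[C@@H]1O[C@]1(C)CCC=C(C)C | intermediate
4 | 3-[(2R,3S)-2-methyl-3-{[(triethylsilyl)oxy]methyl}oxiran-2-yl]propanal | CC[Si](CC)(CC)OC[C@@H]1O[C@]1(C)CCC=O | intermediate
5 | methyl (triphenyl-λ5-phosphanylidene)acetate | COC(=O)C=P(c1ccccc1)(c1ccccc1)c1ccccc1 | starting material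
6 | methyl (2Z)-2-iodo-5-[(2R,3S)-2-methyl-3-{[(triethylsilyl)oxy]methyl}oxiran-2-yl]pent-2-enoate | COC(=O)/C(I)=C/CC[C@@]1(C)O[C@H]1CO[Si](CC)(CC)CC | intermediate
7 | (R)-2,2-dimethyl-1,3-dioxolane-4-carbaldehyde | O=C[C@H]1COC(C)(C)O1 | starting material
8 | methyl acrylate | C=CC(=O)OC | starting material
9 | methyl (3S)-3-[(4R)-2,2-dimethyl-1,3-dioxolan-4-yl]-3-hydroxy-2-methylidenepropanoate | C=C(C(=O)OC)[C@H](O)[C@H]1COC(C)(C)O1 | intermediate
10 | methyl (3S)-3-[(tert-butyldimethylsilyl)oxy]-3-[(4R)-2,2-dimethyl-1,3-dioxolan-4-yl]-2-methylidenepropanoate | C=C(C(=O)OC)[C@H](O[Si](C)(C)C(C)(C)C)[C@H]1COC(C)(C)O1 | intermediate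
11 | methyl (3S,4R)-3-[(tert-butyldimethylsilyl)oxy]-4,5-dihydroxy-2-methylidenepentanoate | C=C(C(=O)OC)[C@H](O[Si](C)(C)C(C)(C)C)[C@H](O)CO | intermediate
12 | methyl (3S,4R)-3-[(tert-butyldimethylsilyl)oxy]-4-hydroxy-2-methylidene-5-[(triethylsilyl)oxy]pentanoate | C=C(C(=O)OC)[C@H](O[Si](C)(C)C(C)(C)C)[C@H](O)CO[Si](CC)(CC)CC | intermediate
13 | methyl (3S,4R)-3-[(tert-butyldimethylsilyl)oxy]-2-methylidene-4-[(2-methylprop-2-enoyl)oxy]-5-[(triethylsilyl)oxy]pentanoate | C=C(C(=O)OC)[C@H](O[Si](C)(C)C(C)(C)C)[C@H](OC(=O)C(C)=C)CO[Si](CC)(CC)CC | intermediate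
14 | methyl (3S,4S)-3-[(tert-butyldimethylsilyl)oxy]-2-methylidene-4-[(2-methylprop-2-enoyl)oxy]-5-oxopentanoate | C=C(C(=O)OC)[C@H](O[Si](C)(C)C(C)(C)C)[C@H](OC(=O)C(C)=C)C=O | intermediate
15 | dimethyl (3S,4R,5S,6E)-3-[(tert-butyldimethylsilyl)oxy]-5-hydroxy-2-methylidene-4-[(2-methylprop-2-enoyl)oxy]-6-{3-[(2R,3S)-2-methyl-3-{[(triethylsilyl)oxy]methyl}oxiran-2-yl]propylidene}heptanedioate | C=C(C(=O)OC)[C@H](O[Si](C)(C)C(C)(C)C)[C@H](OC(=O)C(C)=C)[C@@H](O)/C(C(=O)OC)=C\CC[C@@]1(C)O[C@H]1CO[Si](CC)(CC)CC | intermediate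
16 | dimethyl (3S,4R,5S,6E)-5-(acetyloxy)-3-[(tert-butyldimethylsilyl)oxy]-2-methylidene-4-[(2-methylprop-2-enoyl)oxy]-6-{3-[(2R,3S)-2-methyl-3-{[(triethylsilyl)oxy]methyl}oxiran-2-yl]propylidene}heptanedioate | C=C(C(=O)OC)[C@H](O[Si](C)(C)C(C)(C)C)[C@H](OC(=O)C(C)=C)[C@@H](OC(C)=O)/C(C(=O)OC)=C\CC[C@@]1(C)O[C@H]1CO[Si](CC)(CC)CC | intermediate
17 | dimethyl (3S,4S,5S,6E)-5-(acetyloxy)-3-hydroxy-6-{3-[(2R,3S)-3-(hydroxymethyl)-2-methyloxiran-2-yl]propylidene}-2-methylidene-4-[(2-methylprop-2-enoyl)oxy]heptanedioate | C=C(C(=O)OC)[C@H](O)[C@H](OC(=O)C(C)=C)[C@@H](OC(C)=O)/C(C(=O)OC)=C\CC[C@@]1(C)O[C@H]1CO | intermediate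
18 | dimethyl (3S,4S,5S,6E)-5-(acetyloxy)-6-{3-[(2R,3R)-3-formyl-2-methyloxiran-2-yl]propylidene}-3-hydroxy-2-methylidene-4-[(2-methylprop-2-enoyl)oxy]heptanedioate | C=C(C(=O)OC)[C@H](O)[C@H](OC(=O)C(C)=C)[C@@H](OC(C)=O)/C(C(=O)OC)=C\CC[C@@]1(C)O[C@H]1C=O | intermediate
19 | dimethyl (2Z,4S,5S,6E)-5-(acetyloxy)-2-(bromomethyl)-6-{3-[(2R,3R)-3-formyl-2-methyloxiran-2-yl]propylidene}-4-[(2-methylprop-2-enoyl)oxy]hept-2-enedioate | BrC/C(C(=O)OC)=C\[C@H](OC(=O)C(C)=C)[C@@H](OC(C)=O)/C(C(=O)OC)=C\CC[C@@]1(C)O[C@H]1C=O | intermediate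
20 | hydroxy diester: ten-membered carbocycle of 21 with free 6-OH and a 1-(methoxycarbonyl)vinyl group on C7 (germacrane labels 4R,5S,6R,7S,8S,9S; 1(10)E) | C=C(C)C(=O)O[C@H]1[C@@H](C(=C)C(=O)OC)[C@@H](O)[C@@H]2O[C@]2(C)CC/C=C(/C(=O)OC)[C@@H]1OC(C)=O | intermediate (not isolated)
21 | methyl (1R,2S,4R,7E,9S,10S,11R)-9-(acetyloxy)-4-methyl-12-methylidene-10-[(2-methylprop-2-enoyl)oxy]-13-oxo-3,14-dioxatricyclo[9.3.0.0(2,4)]tetradec-7-ene-8-carboxylate | C=C(C)C(=O)O[C@H]1[C@H]2C(=C)C(=O)O[C@H]2[C@@H]2O[C@]2(C)CC/C=C(/C(=O)OC)[C@@H]1OC(C)=O | target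

## Step count and risks

Total steps: 16. Longest linear sequence: 12 steps (7 → 21, steps 5–16); the nerol branch is 10 steps (steps 1–4, 11–16).

**Most likely to fail, 1: step 16 (macrocyclisation).** The closure has to form a ten-membered ring and set C6 and C7 correctly in one event. The stereochemical argument rests on intermolecular indium allylations of α-oxygenated aldehydes and on closures of this same bond with divalent chromium, not on this exact substrate. The fallback sets out from 18 and comes back at 21. Instead of making the bromide, 18 is converted with Boc2O and DMAP (cat.) in CH2Cl2 at 0 °C into the allylic carbonate dimethyl (3S,4R,5S,6E)-5-(acetyloxy)-3-[(tert-butoxycarbonyl)oxy]-6-{3-[(2R,3R)-3-formyl-2-methyloxiran-2-yl]propylidene}-2-methylidene-4-[(2-methylprop-2-enoyl)oxy]heptanedioate F1. With Pd(PPh3)4 (zerovalent palladium, 5 mol%) and Et2Zn in THF at 0.002 M, the terminal-methylene carbonate ionises in preference to the hindered C9 acetate. The π-allylpalladium is turned by zinc into a nucleophilic allylzinc (umpolung), which adds to the C6 aldehyde in a closed transition state. The zinc alkoxide of 20 then lactonises to 21.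

**Most likely to fail, 2: step 11 (fragment union).** The ligand has to override the Felkin preference of 14, and an α-ester alkenylchromium could lose some olefin geometry. The fallback sets out from 6 and 14 and comes back at 15. The coupling is run without chiral ligand (CrCl2, NiCl2 cat., DMSO/THF, rt), which gives 15 together with its C9 epimer dimethyl (3S,4R,5R,6E)-3-[(tert-butyldimethylsilyl)oxy]-5-hydroxy-2-methylidene-4-[(2-methylprop-2-enoyl)oxy]-6-{3-[(2R,3S)-2-methyl-3-{[(triethylsilyl)oxy]methyl}oxiran-2-yl]propylidene}heptanedioate F2. The mixture is oxidised with Dess–Martin periodinane (NaHCO3, CH2Cl2, 0 °C) to the ketone dimethyl (3S,4S,6E)-3-[(tert-butyldimethylsilyl)oxy]-2-methylidene-4-[(2-methylprop-2-enoyl)oxy]-5-oxo-6-{3-[(2R,3S)-2-methyl-3-{[(triethylsilyl)oxy]methyl}oxiran-2-yl]propylidene}heptanedioate F3. The ketone is reduced at once with NaBH4 and CeCl3·7H2O in MeOH at −78 °C (Luche 1,2-reduction); hydride enters anti to the C8–O bond (polar Felkin–Anh), which for a reduction gives the 8,9-syn alcohol 15. The cold, fast sequence is needed because the alkylidene keto ester can isomerise.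

**Most likely to fail, 3: step 7 (acetonide hydrolysis).** The free diol 11 is a γ-hydroxy α-methylene ester and can lactonise or lose the TBS group under acid. The fallback sets out from 10 and comes back at 12 without passing through the diol. TESOTf and 2,6-lutidine in CH2Cl2 at 0 °C open the acetonide at the less hindered oxygen to give the primary silyl ether and secondary enol ether methyl (3S,4R)-3-[(tert-butyldimethylsilyl)oxy]-2-methylidene-4-(prop-1-en-2-yloxy)-5-[(triethylsilyl)oxy]pentanoate F4. Its enol ether is hydrolysed within minutes by PPTS (cat.) in wet THF at 0 °C to give 12, which is acylated immediately (step 9).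

## Further compounds

F1 | step 16 | dimethyl (3S,4R,5S,6E)-5-(acetyloxy)-3-[(tert-butoxycarbonyl)oxy]-6-{3-[(2R,3R)-3-formyl-2-methyloxiran-2-yl]propylidene}-2-methylidene-4-[(2-methylprop-2-enoyl)oxy]heptanedioate | C=C(C(=O)OC)[C@H](OC(=O)OC(C)(C)C)[C@H](OC(=O)C(C)=C)[C@@H](OC(C)=O)/C(C(=O)OC)=C\CC[C@@]1(C)O[C@H]1C=O
F2 | step 11 | dimethyl (3S,4R,5R,6E)-3-[(tert-butyldimethylsilyl)oxy]-5-hydroxy-2-methylidene-4-[(2-methylprop-2-enoyl)oxy]-6-{3-[(2R,3S)-2-methyl-3-{[(triethylsilyl)oxy]methyl}oxiran-2-yl]propylidene}heptanedioate | C=C(C(=O)OC)[C@H](O[Si](C)(C)C(C)(C)C)[C@H](OC(=O)C(C)=C)[C@H](O)/C(C(=O)OC)=C\CC[C@@]1(C)O[C@H]1CO[Si](CC)(CC)CC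
F3 | step 11 | dimethyl (3S,4S,6E)-3-[(tert-butyldimethylsilyl)oxy]-2-methylidene-4-[(2-methylprop-2-enoyl)oxy]-5-oxo-6-{3-[(2R,3S)-2-methyl-3-{[(triethylsilyl)oxy]methyl}oxiran-2-yl]propylidene}heptanedioate | C=C(C(=O)OC)[C@H](O[Si](C)(C)C(C)(C)C)[C@H](OC(=O)C(C)=C)C(=O)/C(C(=O)OC)=C\CC[C@@]1(C)O[C@H]1CO[Si](CC)(CC)CC
F4 | step 7 | methyl (3S,4R)-3-[(tert-butyldimethylsilyl)oxy]-2-methylidene-4-(prop-1-en-2-yloxy)-5-[(triethylsilyl)oxy]pentanoate | C=C(C(=O)OC)[C@H](O[Si](C)(C)C(C)(C)C)[C@H](OC(C)=C)CO[Si](CC)(CC)CC
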